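**Retrosynthetic overview**
- Laxiflorin ⇐ global desilylation of its tris-TBS ether; the C8–prenyl bond ⇐ para-Claisen (Claisen then Cope, two [3,3] shifts) of a 5-O-prenyl ether whose C6 is blocked.
- 5-O-prenyl ether ⇐ Mitsunobu etherification; the C6 CH2CH2OH arm ⇐ ozonolysis/NaBH4 of a 6-allyl group ⇐ ortho-Claisen [3,3] of the 5-O-allyl ether (C6 is the only open ortho carbon).
- 5-O-allyl ether ⇐ Mitsunobu on 7,4'-bis-O-TBS-(2S)-homoeriodictyol ⇐ natural (2S)-homoeriodictyol, which carries C2.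
- Ring order: no ring is built; rings A, C and B arrive intact in the flavanone, and the route only substitutes ring A, C6 first, then C8.

Assumption: natural (2S)-homoeriodictyol (compound 1, from Eriodictyon, also sold as its sodium salt) is bought enantiomerically enriched; ee is checked by chiral HPLC and upgraded by crystallization if needed.

**Route**

Step 1
Reactants: 1 (2S)-homoeriodictyol [(2S)-5,7-dihydroxy-2-(4-hydroxy-3-methoxyphenyl)chroman-4-one]
Product: 2 (2S)-7-(tert-butyldimethylsilyloxy)-2-[4-(tert-butyldimethylsilyloxy)-3-methoxyphenyl]-5-hydroxychroman-4-one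
Conditions: TBSCl (2.2 equiv), imidazole (5 equiv), DMF, 0 °C to rt
Reagents that add atoms: tert-butyldimethylsilyl chloride (TBSCl), CC(C)(C)[Si](C)(C)Cl
Why: Silyl ether formation hits only the 7- and 4'-phenols because the 5-OH is locked in a hydrogen bond to the C4 carbonyl, and the weak base imidazole does not open the chromanone ring, so C2 stays S.

Step 2
Reactants: 2 bis-silyl ether from step 1; 3 allyl alcohol (prop-2-en-1-ol)
Product: 4 (2S)-5-(allyloxy)-7-(tert-butyldimethylsilyloxy)-2-[4-(tert-butyldimethylsilyloxy)-3-methoxyphenyl]chroman-4-one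
Conditions: PPh3 (1.5 equiv), DIAD (1.5 equiv), THF, 0 °C to rt
Reagents that add atoms: none
Why: Mitsunobu etherification of the only remaining acidic OH (the chelated 5-phenol) with a primary allylic alcohol runs under essentially neutral conditions, avoiding the base-mediated retro-oxa-Michael opening to the chalcone that would racemize C2.

Step 3
Reactants: 4 5-O-allyl ether
Product: 6 (2S)-6-allyl-7-(tert-butyldimethylsilyloxy)-2-[4-(tert-butyldimethylsilyloxy)-3-methoxyphenyl]-5-hydroxychroman-4-one, via 6-allyl ortho-dienone 5 (not isolated)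
Conditions: degassed 1,2-dichlorobenzene, 180 °C, sealed tube, 2–4 h
Reagents that add atoms: none
Why: Aromatic Claisen rearrangement ([3,3]-sigmatropic shift): the allyl group can only reach C6 because the other ortho carbon (C4a) is the ring fusion, dienone 5 enolizes at once to the chelated phenol, and the neutral base-free medium leaves C2 untouched.

Step 4
Reactants: 6 6-allyl phenol
Product: 8 (2S)-7-(tert-butyldimethylsilyloxy)-2-[4-(tert-butyldimethylsilyloxy)-3-methoxyphenyl]-5-hydroxy-6-(2-hydroxyethyl)chroman-4-one, via arylacetaldehyde 7 (not isolated)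
Conditions: O3, CH2Cl2/MeOH (3:1), −78 °C, stop at full conversion, N2 purge; then NaBH4 (3 equiv), −78 to 0 °C; aq NH4Cl
Reagents that add atoms: ozone, [O-][O+]=O
Why: Ozonolysis with reductive borohydride work-up: the isolated terminal alkene reacts with ozone far faster than the acylated, silylated arenes, and the peroxidic products collapse to aldehyde 7, which NaBH4 reduces at low temperature much faster than the C4 ketone, deactivated as a chelated vinylogous ester.

Step 5
Reactants: 8 primary alcohol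
Product: 9 (2S)-7-(tert-butyldimethylsilyloxy)-6-[2-(tert-butyldimethylsilyloxy)ethyl]-2-[4-(tert-butyldimethylsilyloxy)-3-methoxyphenyl]-5-hydroxychroman-4-one
Conditions: TBSCl (1.2 equiv), imidazole (2.5 equiv), CH2Cl2, 0 °C
Reagents that add atoms: tert-butyldimethylsilyl chloride (TBSCl), CC(C)(C)[Si](C)(C)Cl
Why: Silyl ether formation is selective for the unhindered primary alcohol over the hydrogen-bonded 5-phenol, and it masks the alcohol that would otherwise cyclize onto O5 to a dihydrobenzofuran under Mitsunobu conditions.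

Step 6
Reactants: 9 tris-silyl ether; 10 prenyl alcohol (3-methylbut-2-en-1-ol)
Product: 11 (2S)-7-(tert-butyldimethylsilyloxy)-6-[2-(tert-butyldimethylsilyloxy)ethyl]-2-[4-(tert-butyldimethylsilyloxy)-3-methoxyphenyl]-5-[(3-methylbut-2-en-1-yl)oxy]chroman-4-one
Conditions: PPh3 (2 equiv), DIAD (2 equiv), THF, 0 °C to rt
Reagents that add atoms: none
Why: Second Mitsunobu etherification: the 5-OH is again the only acidic OH, and the neutral conditions give the primary prenyl ether by direct displacement without ring opening at C2.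

Step 7
Reactants: 11 5-O-prenyl ether
Product: 14 (2S)-7-(tert-butyldimethylsilyloxy)-6-[2-(tert-butyldimethylsilyloxy)ethyl]-2-[4-(tert-butyldimethylsilyloxy)-3-methoxyphenyl]-5-hydroxy-8-(3-methylbut-2-en-1-yl)chroman-4-one, via 6-(2-methylbut-3-en-2-yl) ortho-dienone 12 (not isolated), via 8-prenyl para-dienone 13 (not isolated)
Conditions: Eu(fod)3 (fod = 6,6,7,7,8,8,8-heptafluoro-2,2-dimethyloctane-3,5-dionate; 10 mol %), PhCl, 80 °C
Reagents that add atoms: none
Why: Para-Claisen (Claisen–Cope) rearrangement, two consecutive [3,3]-sigmatropic shifts accelerated by chelation of Eu(fod)3 between the C4 carbonyl and O5: the first shift puts a reverse-prenyl group on the blocked C6, dienone 12 cannot enolize, so a Cope shift carries the group to C8 with a second allylic inversion (normal prenyl), and dienone 13 aromatizes, with C2 not involved.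

Step 8
Reactants: 14 tris-silyl ether of the target
Product: 15 laxiflorin [(2S)-5,7-dihydroxy-6-(2-hydroxyethyl)-2-(4-hydroxy-3-methoxyphenyl)-8-(3-methylbut-2-en-1-yl)chroman-4-one]
Conditions: TBAF (4 equiv), AcOH (4 equiv), THF, 0 °C to rt
Reagents that add atoms: none
Why: Fluoride-mediated desilylation buffered with acetic acid cleaves the two aryl and the primary silyl ethers without free phenoxide base (no chalcone opening, C2 stays S) and without acid that could cyclize the prenyl group onto the 7-OH.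

**Compound list**

1 | (2S)-homoeriodictyol | COc1cc([C@@H]2CC(=O)c3c(O)cc(O)cc3O2)ccc1O | starting material
2 | (2S)-7-(tert-butyldimethylsilyloxy)-2-[4-(tert-butyldimethylsilyloxy)-3-methoxyphenyl]-5-hydroxychroman-4-one | COc1cc([C@@H]2CC(=O)c3c(O)cc(O[Si](C)(C)C(C)(C)C)cc3O2)ccc1O[Si](C)(C)C(C)(C)C | intermediate
3 | allyl alcohol | C=CCO | starting material
4 | (2S)-5-(allyloxy)-7-(tert-butyldimethylsilyloxy)-2-[4-(tert-butyldimethylsilyloxy)-3-methoxyphenyl]chroman-4-one | COc1cc([C@@H]2CC(=O)c3c(OCC=C)cc(O[Si](C)(C)C(C)(C)C)cc3O2)ccc1O[Si](C)(C)C(C)(C)C | intermediate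
5 | (2S)-6-allyl-7-(tert-butyldimethylsilyloxy)-2-[4-(tert-butyldimethylsilyloxy)-3-methoxyphenyl]-2,3-dihydro-6H-chromene-4,5-dione (ortho-dienone, both C6 epimers) | COc1cc([C@@H]2CC(=O)C3=C(O2)C=C(O[Si](C)(C)C(C)(C)C)C(CC=C)C3=O)ccc1O[Si](C)(C)C(C)(C)C | intermediate (not isolated)
6 | (2S)-6-allyl-7-(tert-butyldimethylsilyloxy)-2-[4-(tert-butyldimethylsilyloxy)-3-methoxyphenyl]-5-hydroxychroman-4-one | COc1cc([C@@H]2CC(=O)c3c(O)c(CC=C)c(O[Si](C)(C)C(C)(C)C)cc3O2)ccc1O[Si](C)(C)C(C)(C)C | intermediate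
7 | 2-{(2S)-7-(tert-butyldimethylsilyloxy)-2-[4-(tert-butyldimethylsilyloxy)-3-methoxyphenyl]-5-hydroxy-4-oxochroman-6-yl}acetaldehyde | COc1cc([C@@H]2CC(=O)c3c(O)c(CC=O)c(O[Si](C)(C)C(C)(C)C)cc3O2)ccc1O[Si](C)(C)C(C)(C)C | intermediate (not isolated)
8 | (2S)-7-(tert-butyldimethylsilyloxy)-2-[4-(tert-butyldimethylsilyloxy)-3-methoxyphenyl]-5-hydroxy-6-(2-hydroxyethyl)chroman-4-one | COc1cc([C@@H]2CC(=O)c3c(O)c(CCO)c(O[Si](C)(C)C(C)(C)C)cc3O2)ccc1O[Si](C)(C)C(C)(C)C | intermediate
9 | (2S)-7-(tert-butyldimethylsilyloxy)-6-[2-(tert-butyldimethylsilyloxy)ethyl]-2-[4-(tert-butyldimethylsilyloxy)-3-methoxyphenyl]-5-hydroxychroman-4-one | COc1cc([C@@H]2CC(=O)c3c(O)c(CCO[Si](C)(C)C(C)(C)C)c(O[Si](C)(C)C(C)(C)C)cc3O2)ccc1O[Si](C)(C)C(C)(C)C | intermediate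
10 | prenyl alcohol (3-methylbut-2-en-1-ol) | CC(C)=CCO | starting material
11 | (2S)-7-(tert-butyldimethylsilyloxy)-6-[2-(tert-butyldimethylsilyloxy)ethyl]-2-[4-(tert-butyldimethylsilyloxy)-3-methoxyphenyl]-5-[(3-methylbut-2-en-1-yl)oxy]chroman-4-one | COc1cc([C@@H]2CC(=O)c3c(OCC=C(C)C)c(CCO[Si](C)(C)C(C)(C)C)c(O[Si](C)(C)C(C)(C)C)cc3O2)ccc1O[Si](C)(C)C(C)(C)C | intermediate
12 | (2S)-7-(tert-butyldimethylsilyloxy)-6-[2-(tert-butyldimethylsilyloxy)ethyl]-2-[4-(tert-butyldimethylsilyloxy)-3-methoxyphenyl]-6-(2-methylbut-3-en-2-yl)-2,3-dihydro-6H-chromene-4,5-dione (ortho-dienone, both C6 epimers) | COc1cc([C@@H]2CC(=O)C3=C(O2)C=C(O[Si](C)(C)C(C)(C)C)C(CCO[Si](C)(C)C(C)(C)C)(C(C)(C)C=C)C3=O)ccc1O[Si](C)(C)C(C)(C)C | intermediate (not isolated)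
13 | (2S)-7-(tert-butyldimethylsilyloxy)-6-[2-(tert-butyldimethylsilyloxy)ethyl]-2-[4-(tert-butyldimethylsilyloxy)-3-methoxyphenyl]-8-(3-methylbut-2-en-1-yl)-2,3-dihydro-8H-chromene-4,5-dione (para-dienone, both C8 epimers) | COc1cc([C@@H]2CC(=O)C3=C(O2)C(CC=C(C)C)C(O[Si](C)(C)C(C)(C)C)=C(CCO[Si](C)(C)C(C)(C)C)C3=O)ccc1O[Si](C)(C)C(C)(C)C | intermediate (not isolated)
14 | (2S)-7-(tert-butyldimethylsilyloxy)-6-[2-(tert-butyldimethylsilyloxy)ethyl]-2-[4-(tert-butyldimethylsilyloxy)-3-methoxyphenyl]-5-hydroxy-8-(3-methylbut-2-en-1-yl)chroman-4-one | COc1cc([C@@H]2CC(=O)c3c(O)c(CCO[Si](C)(C)C(C)(C)C)c(O[Si](C)(C)C(C)(C)C)c(CC=C(C)C)c3O2)ccc1O[Si](C)(C)C(C)(C)C | intermediate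
15 | laxiflorin, (2S)-5,7-dihydroxy-6-(2-hydroxyethyl)-2-(4-hydroxy-3-methoxyphenyl)-8-(3-methylbut-2-en-1-yl)chroman-4-one | COc1cc([C@@H]2CC(=O)c3c(O)c(CCO)c(O)c(CC=C(C)C)c3O2)ccc1O | target

**Totals**

Total step count: 8. Longest linear sequence: 8 steps (1 to 15). The single stereocenter (C2, S) is bought in 1 and never touched; every step is neutral, buffered or cold so that the chromanone ring is not opened to the chalcone.

**Three steps most likely to fail**

Step 4. Ozone may attack the electron-rich rings, and borohydride in methanol may touch the C4 ketone or the aryl silyl ethers. The fallback sets out from 2 and comes back at 8, replacing the Claisen/ozonolysis arm (steps 2 to 4) by cross-coupling and hydroboration. Iodination of 2 with benzyltrimethylammonium dichloroiodate and CaCO3 in CH2Cl2/MeOH at rt, directed ortho to the chelated 5-OH, gives (2S)-7-(tert-butyldimethylsilyloxy)-2-[4-(tert-butyldimethylsilyloxy)-3-methoxyphenyl]-5-hydroxy-6-iodochroman-4-one F1. Stille coupling with tributyl(vinyl)stannane (Pd(PPh3)4, toluene, 100 °C) gives (2S)-7-(tert-butyldimethylsilyloxy)-2-[4-(tert-butyldimethylsilyloxy)-3-methoxyphenyl]-5-hydroxy-6-vinylchroman-4-one F2. Anti-Markovnikov hydroboration with 9-BBN (THF, 0 °C to rt) and oxidation with NaBO3·4H2O then gives 8.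

Step 6. The 5-OH is now chelated and flanked on both sides, so the Mitsunobu reaction may stall or lose prenyl alcohol as isoprene. The fallback sets out from 9 and comes back at 14, bypassing steps 6 and 7 by a halogenation and cross-coupling. NIS in DMF at 0 °C iodinates the only free ring A position (C8, para to the 5-OH) to give (2S)-7-(tert-butyldimethylsilyloxy)-6-[2-(tert-butyldimethylsilyloxy)ethyl]-2-[4-(tert-butyldimethylsilyloxy)-3-methoxyphenyl]-5-hydroxy-8-iodochroman-4-one F3. Stille coupling with tributyl(3-methylbut-2-en-1-yl)stannane (Pd2(dba)3, AsPh3, LiCl, DMF, 60 °C) gives 14 with the linear prenyl group.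

Step 7. The blocked ortho-dienone 12 may fragment (loss of the C5 unit) or stop short of the Cope shift. The fallback sets out from 8 and comes back at the target 15, installing the prenyl group by electrophilic substitution without protecting groups. Desilylation of 8 with TBAF/AcOH in THF gives (2S)-5,7-dihydroxy-6-(2-hydroxyethyl)-2-(4-hydroxy-3-methoxyphenyl)chroman-4-one F4. Friedel–Crafts prenylation of F4 with 2-methylbut-3-en-2-ol and BF3·OEt2 in dioxane at rt can only occur at C8 on ring A and gives 15 directly; the yield is expected to be modest, and chroman formation is limited by short reaction time.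

**Further compounds**

F1 | step 4 | (2S)-7-(tert-butyldimethylsilyloxy)-2-[4-(tert-butyldimethylsilyloxy)-3-methoxyphenyl]-5-hydroxy-6-iodochroman-4-one | COc1cc([C@@H]2CC(=O)c3c(O)c(I)c(O[Si](C)(C)C(C)(C)C)cc3O2)ccc1O[Si](C)(C)C(C)(C)C
F2 | step 4 | (2S)-7-(tert-butyldimethylsilyloxy)-2-[4-(tert-butyldimethylsilyloxy)-3-methoxyphenyl]-5-hydroxy-6-vinylchroman-4-one | COc1cc([C@@H]2CC(=O)c3c(O)c(C=C)c(O[Si](C)(C)C(C)(C)C)cc3O2)ccc1O[Si](C)(C)C(C)(C)C
F3 | step 6 | (2S)-7-(tert-butyldimethylsilyloxy)-6-[2-(tert-butyldimethylsilyloxy)ethyl]-2-[4-(tert-butyldimethylsilyloxy)-3-methoxyphenyl]-5-hydroxy-8-iodochroman-4-one | COc1cc([C@@H]2CC(=O)c3c(O)c(CCO[Si](C)(C)C(C)(C)C)c(O[Si](C)(C)C(C)(C)C)c(I)c3O2)ccc1O[Si](C)(C)C(C)(C)C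
F4 | step 7 | (2S)-5,7-dihydroxy-6-(2-hydroxyethyl)-2-(4-hydroxy-3-methoxyphenyl)chroman-4-one | COc1cc([C@@H]2CC(=O)c3c(O)c(CCO)c(O)cc3O2)ccc1O
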